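**Retrosynthetic overview**

- The target is the all-cis (2R,3R,4R) oxolane: veratryl on C2, CH2OH on C3, 3,4,5-trimethoxybenzoyl on C4, C5 a CH2.
- The feature the strategy rests on: O1–C5H2–C4 plus the carbonyl carbon on C4 is the O–CH2–CH–CH= chain of 2-vinyloxirane (its terminal CH2 is cut off later). C2–C3 plus the CH2OH carbon is the benzylidene carbon, central carbon and one ester carbon of dimethyl veratrylidenemalonate.
- Key disconnection: O1–C2 and C3–C4, made together in a ligand-controlled palladium (3+2) cycloaddition of the racemic epoxide. It closes the oxolane, the only ring of the target, and sets C2 and C4 cis.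
- The C4 vinyl group becomes an aldehyde, then an aryl carbinol whose oxygen closes a temporary cis-fused γ-lactone onto one C3 ester. Loss of the other ester then fixes C3 on the same face.
- The lactone is reduced to the diol and the benzylic alcohol is oxidised to the ketone. Ring order: oxolane, then temporary lactone, then lactone opened.

Key step: step 2

Assumption 1: the (R,R) ligand antipode is written for the cycloaddition; if the first run shows the opposite sense of induction, the (S,S) antipode is used with nothing else changed.
Assumption 2: the carbinol carbon made by the aryl addition is not controlled and is carried as both epimers (drawn without a wedge) until the final oxidation removes it.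

**Route**

Step 1
Reactants: 1 veratraldehyde; 2 dimethyl malonate
Product: 3 dimethyl 2-(3,4-dimethoxybenzylidene)malonate
Conditions: piperidine (cat.), AcOH (cat.), toluene, reflux, azeotropic removal of water
Reagents that add atoms: none
Why: Knoevenagel condensation driven to completion by water removal; the two esters are identical, so the alkene has no geometric isomers.

Step 2
Reactants: 3 dimethyl 2-(3,4-dimethoxybenzylidene)malonate; 4 racemic 2-vinyloxirane
Product: 7 dimethyl (2S,4R)-2-(3,4-dimethoxyphenyl)-4-vinyloxolane-3,3-dicarboxylate (2,4-cis), via alkoxide π-allylpalladium zwitterion 5 (not isolated), via malonate π-allylpalladium zwitterion 6 (not isolated)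
Conditions: Pd2(dba)3·CHCl3 (2.5 mol %), N,N'-[(1R,2R)-cyclohexane-1,2-diyl]bis[2-(diphenylphosphanyl)benzamide] (7.5 mol %), THF, 40 °C, 4 (2.5 equiv) added slowly
Reagents that add atoms: none
Why: Zerovalent palladium opens both enantiomers of 4 with inversion to the alkoxide π-allyl zwitterion 5, whose oxygen adds reversibly to the benzylidene carbon of 3 (O1–C2) to give the malonate carbanion 6, and this carbanion attacks the substituted allyl terminus on the face away from palladium (C3–C4) and releases the catalyst. The closest known reaction type is the palladium-catalysed formal (3+2) cycloaddition of vinyl epoxides with doubly activated alkenes, run here as a dynamic kinetic asymmetric transformation of the kind well established for 2-vinyloxirane with this ligand class. The oxolane, the only ring formed, closes in a 5-exo mode on the π-allyl unit, the branched carbon being chosen because attack at the terminal carbon would need a seven-membered ring. C4 is controlled by the ligand: the two diastereomeric π-allyl complexes exchange faces by π–σ–π isomerisation through the unsubstituted CH2 terminus faster than they cyclise, so the racemate drains through the one complex that the chiral pocket allows to close. C2 is controlled by relay from C4: because the oxa-Michael addition is reversible, C2 is selected in the C–C closure, where the envelope with veratryl and the allyl residue both pseudo-equatorial leads to the 2,4-cis ring. The step needs 2,4-cis diastereoselectivity, high enantioselectivity and capture of 5 before it isomerises or oligomerises; the geminal diester secures the reversibility and a soft carbon nucleophile, and a low stationary concentration of 4 compensates for the low electrophilicity of the veratrylidene acceptor.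

Step 3
Reactants: 7 dimethyl (2S,4R)-2-(3,4-dimethoxyphenyl)-4-vinyloxolane-3,3-dicarboxylate
Product: 9 dimethyl (2S,4R)-2-(3,4-dimethoxyphenyl)-4-formyloxolane-3,3-dicarboxylate, via secondary ozonide 8 (not isolated)
Conditions: O3, CH2Cl2, −78 °C (Sudan Red 7B indicator); then PPh3, −78 °C → rt; crude aldehyde used at once
Reagents that add atoms: ozone, [O-][O+]=O
Why: Ozonolysis with reductive work-up: the terminal alkene takes up O3 much faster than the dimethoxyarene at −78 °C when the gas is stopped at the indicator end-point, and neutral reduction of ozonide 8 by PPh3 frees the aldehyde without enolising C4, so the 2,4-cis relationship should be kept.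

Step 4
Reactants: 10 5-bromo-1,2,3-trimethoxybenzene
Product: 11 3,4,5-trimethoxyphenylmagnesium bromide
Conditions: Mg turnings, I2 (cat.), THF, reflux
Reagents that add atoms: magnesium, [Mg]
Why: Grignard reagent formation by insertion of magnesium into the aryl C–Br bond, routine for this aryl bromide in THF.

Step 5
Reactants: 9 dimethyl (2S,4R)-2-(3,4-dimethoxyphenyl)-4-formyloxolane-3,3-dicarboxylate; 11 3,4,5-trimethoxyphenylmagnesium bromide
Product: 13 methyl (3aR,6S,6aS)-6-(3,4-dimethoxyphenyl)-1-oxo-3-(3,4,5-trimethoxyphenyl)tetrahydro-1H,3H-furo[3,4-c]furan-6a-carboxylate (cis-fused lactone ester; both C3 epimers), via bromomagnesium alkoxide 12 (not isolated)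
Conditions: 11 (1.2 equiv) added to 9, THF, −78 °C → rt; aq NH4Cl
Reagents that add atoms: none
Why: Grignard addition to the aldehyde, far faster at −78 °C than attack on the hindered geminal esters, followed on warming by lactonisation of alkoxide 12 onto the only ester a five-membered ring can reach, the one cis to the C4 side chain; the carbinol carbon forms unselectively and is erased in step 8, while the quaternary carbon becomes stereogenic (6aS) solely through this cis ring fusion.

Step 6
Reactants: 13 methyl (3aR,6S,6aS)-6-(3,4-dimethoxyphenyl)-1-oxo-3-(3,4,5-trimethoxyphenyl)tetrahydro-1H,3H-furo[3,4-c]furan-6a-carboxylate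
Product: 15 (3aR,6R,6aS)-6-(3,4-dimethoxyphenyl)-3-(3,4,5-trimethoxyphenyl)tetrahydro-1H,3H-furo[3,4-c]furan-1-one (cis-fused lactone; veratryl on the concave face; both C3 epimers), via lithium carboxylate 14 (not isolated)
Conditions: LiCl, H2O (2 equiv), DMSO, 150 °C
Reagents that add atoms: none
Why: Krapcho dealkoxycarbonylation: chloride demethylates the ester, carboxylate 14 loses CO2 because it sits on the lactone α-carbon, and the resulting lactone enolate can be protonated only to the cis-fused bicyclo[3.3.0] lactone, which places the ring-fusion hydrogen of C3 syn to that of C4 and so the future CH2OH carbon cis to both neighbours.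

Step 7
Reactants: 15 (3aR,6R,6aS)-6-(3,4-dimethoxyphenyl)-3-(3,4,5-trimethoxyphenyl)tetrahydro-1H,3H-furo[3,4-c]furan-1-one
Product: 16 [(3R,4R,5R)-5-(3,4-dimethoxyphenyl)-4-(hydroxymethyl)oxolan-3-yl](3,4,5-trimethoxyphenyl)methanol (both carbinol epimers)
Conditions: LiAlH4, THF, 0 °C → rt; aq potassium sodium tartrate
Reagents that add atoms: none
Why: LiAlH4 reduction of a lactone to the 1,4-diol, which touches no stereocentre because hydride delivery to the lactone carbonyl is much faster than enolisation at the ring-fusion carbon.

Step 8
Reactants: 16 [(3R,4R,5R)-5-(3,4-dimethoxyphenyl)-4-(hydroxymethyl)oxolan-3-yl](3,4,5-trimethoxyphenyl)methanol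
Product: 17 [(3R,4R,5R)-5-(3,4-dimethoxyphenyl)-4-(hydroxymethyl)oxolan-3-yl](3,4,5-trimethoxyphenyl)methanone (target, CNP0271206.2)
Conditions: MnO2 (activated, excess), CH2Cl2, rt; filtration through Celite
Reagents that add atoms: none
Why: Chemoselective benzylic alcohol oxidation with MnO2, which converts both carbinol epimers into the one aryl ketone and leaves the saturated primary alcohol, under neutral heterogeneous conditions that should not epimerise the new α-keto centre C4 or open the β-alkoxy ketone.

**Compound list**

1 | veratraldehyde (3,4-dimethoxybenzaldehyde) | COc1ccc(C=O)cc1OC | starting material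
2 | dimethyl malonate | COC(=O)CC(=O)OC | starting material
3 | dimethyl 2-(3,4-dimethoxybenzylidene)malonate | COC(=O)C(=Cc1ccc(OC)c(OC)c1)C(=O)OC | intermediate
4 | racemic 2-vinyloxirane | C=CC1CO1 | starting material
5 | alkoxide π-allylpalladium zwitterion from 4 (not isolated; bisphosphine left out of the SMILES, allyl drawn η1) | [O-]C/C=C/C[Pd+] | intermediate
6 | malonate π-allylpalladium zwitterion, oxa-Michael adduct of 5 to 3 (not isolated; same simplification, C2 still reversible) | COC(=O)[C-](C(=O)OC)C(OC/C=C/C[Pd+])c1ccc(OC)c(OC)c1 | intermediate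
7 | dimethyl (2S,4R)-2-(3,4-dimethoxyphenyl)-4-vinyloxolane-3,3-dicarboxylate, 2,4-cis | COc1ccc([C@@H]2OC[C@H](C=C)C2(C(=O)OC)C(=O)OC)cc1OC | intermediate
8 | secondary ozonide of 7, a 1,2,4-trioxolan-3-yl group on C4 (not isolated; ozonide carbon unassigned) | COc1ccc([C@@H]2OC[C@H](C3OCOO3)C2(C(=O)OC)C(=O)OC)cc1OC | intermediate
9 | dimethyl (2S,4R)-2-(3,4-dimethoxyphenyl)-4-formyloxolane-3,3-dicarboxylate | COc1ccc([C@@H]2OC[C@H](C=O)C2(C(=O)OC)C(=O)OC)cc1OC | intermediate
10 | 5-bromo-1,2,3-trimethoxybenzene | COc1cc(Br)cc(OC)c1OC | starting material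
11 | 3,4,5-trimethoxyphenylmagnesium bromide | COc1cc([Mg]Br)cc(OC)c1OC | intermediate
12 | bromomagnesium alkoxide of dimethyl (2S,4R)-2-(3,4-dimethoxyphenyl)-4-[hydroxy(3,4,5-trimethoxyphenyl)methyl]oxolane-3,3-dicarboxylate (not isolated; carbinol epimers) | COc1ccc([C@@H]2OC[C@H](C(O[Mg]Br)c3cc(OC)c(OC)c(OC)c3)C2(C(=O)OC)C(=O)OC)cc1OC | intermediate
13 | methyl (3aR,6S,6aS)-6-(3,4-dimethoxyphenyl)-1-oxo-3-(3,4,5-trimethoxyphenyl)tetrahydro-1H,3H-furo[3,4-c]furan-6a-carboxylate, cis-fused, epimers at C3 | COc1ccc([C@@H]2OC[C@@H]3C(c4cc(OC)c(OC)c(OC)c4)OC(=O)[C@]23C(=O)OC)cc1OC | intermediate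
14 | lithium carboxylate from demethylation of 13 (not isolated) | COc1ccc([C@@H]2OC[C@@H]3C(c4cc(OC)c(OC)c(OC)c4)OC(=O)[C@]23C(=O)[O-])cc1OC.[Li+] | intermediate
15 | (3aR,6R,6aS)-6-(3,4-dimethoxyphenyl)-3-(3,4,5-trimethoxyphenyl)tetrahydro-1H,3H-furo[3,4-c]furan-1-one, cis-fused, veratryl on the concave face, epimers at C3 | COc1ccc([C@@H]2OC[C@@H]3C(c4cc(OC)c(OC)c(OC)c4)OC(=O)[C@H]23)cc1OC | intermediate
16 | [(3R,4R,5R)-5-(3,4-dimethoxyphenyl)-4-(hydroxymethyl)oxolan-3-yl](3,4,5-trimethoxyphenyl)methanol, all-cis ring, carbinol epimers | COc1ccc([C@@H]2OC[C@H](C(O)c3cc(OC)c(OC)c(OC)c3)[C@@H]2CO)cc1OC | intermediate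
17 | [(3R,4R,5R)-5-(3,4-dimethoxyphenyl)-4-(hydroxymethyl)oxolan-3-yl](3,4,5-trimethoxyphenyl)methanone | COc1ccc([C@@H]2OC[C@H](C(=O)c3cc(OC)c(OC)c(OC)c3)[C@@H]2CO)cc1OC | target

**Step count**

Total steps: 8. Longest linear sequence: 7 (steps 1, 2, 3, 5, 6, 7, 8); step 4 is a one-step side branch.

**Steps most likely to fail**

Step 2. The electron-rich acceptor may trap the alkoxide too slowly, so that the zwitterion is lost to isomerisation and oligomerisation, and the ring closure may then run with poor facial control. The fallback sets out from 1. Condensation with 2,2-dimethyl-1,3-dioxane-4,6-dione (piperidinium acetate, EtOH, rt) should give the far more electrophilic 5-(3,4-dimethoxybenzylidene)-2,2-dimethyl-1,3-dioxane-4,6-dione F1. The same Pd2(dba)3·CHCl3/ligand system with 4 should give the spiro cycloadduct (1S,4R)-1-(3,4-dimethoxyphenyl)-4-ethenyl-8,8-dimethyl-2,7,9-trioxaspiro[4.5]decane-6,10-dione F2. NaOMe in MeOH should open the dioxanedione with loss of acetone to the sodium half-ester carboxylate F3, and MeI in DMF should methylate it. The fallback comes back to the route at 7.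

Step 6. At 150 °C the transient lactone enolate may expel the ring oxygen β to it, which opens the oxolane and scrambles the veratryl-bearing carbon on re-closure; the benzylic lactone C–O bond may also ionise. The fallback sets out from 13. LiOH in THF/H2O at rt saponifies ester and lactone, and no enolate can form at the quaternary carbon. Acidification to pH 3 should reclose the cis lactone and give (3aR,6S,6aS)-6-(3,4-dimethoxyphenyl)-1-oxo-3-(3,4,5-trimethoxyphenyl)tetrahydro-1H,3H-furo[3,4-c]furan-6a-carboxylic acid F4. Heating F4 in toluene at 100–110 °C should decarboxylate it through the neutral enol. The fallback comes back to the route at 15.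

Step 5. The basic reagent may deprotonate the carbon next to the formyl group, with epimerisation there or β-elimination of the ring oxygen, and one carbinol epimer may lactonise incompletely. The fallback sets out from 9. Base-free rhodium-catalysed 1,2-addition of 3,4,5-trimethoxyphenylboronic acid (Rh(acac)(coe)2, P(t-Bu)3, DME/H2O, rt) should give dimethyl (2S,4R)-2-(3,4-dimethoxyphenyl)-4-[hydroxy(3,4,5-trimethoxyphenyl)methyl]oxolane-3,3-dicarboxylate F5. F5 is then lactonised in a separate operation with catalytic pyridinium p-toluenesulfonate in toluene at 60 °C. The fallback comes back to the route at 13.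

**Further compounds**

F1 | step 2 | 5-(3,4-dimethoxybenzylidene)-2,2-dimethyl-1,3-dioxane-4,6-dione | COc1ccc(C=C2C(=O)OC(C)(C)OC2=O)cc1OC
F2 | step 2 | (1S,4R)-1-(3,4-dimethoxyphenyl)-4-ethenyl-8,8-dimethyl-2,7,9-trioxaspiro[4.5]decane-6,10-dione | COc1ccc([C@@H]2OC[C@H](C=C)C23C(=O)OC(C)(C)OC3=O)cc1OC
F3 | step 2 | sodium (2S,4R)-2-(3,4-dimethoxyphenyl)-4-ethenyl-3-(methoxycarbonyl)oxolane-3-carboxylate (either configuration at C3) | COc1ccc([C@@H]2OC[C@H](C=C)C2(C(=O)OC)C(=O)[O-])cc1OC.[Na+]
F4 | step 6 | (3aR,6S,6aS)-6-(3,4-dimethoxyphenyl)-1-oxo-3-(3,4,5-trimethoxyphenyl)tetrahydro-1H,3H-furo[3,4-c]furan-6a-carboxylic acid (epimers at C3) | COc1ccc([C@@H]2OC[C@@H]3C(c4cc(OC)c(OC)c(OC)c4)OC(=O)[C@]23C(=O)O)cc1OC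
F5 | step 5 | dimethyl (2S,4R)-2-(3,4-dimethoxyphenyl)-4-[hydroxy(3,4,5-trimethoxyphenyl)methyl]oxolane-3,3-dicarboxylate (carbinol epimers) | COc1ccc([C@@H]2OC[C@H](C(O)c3cc(OC)c(OC)c(OC)c3)C2(C(=O)OC)C(=O)OC)cc1OC
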